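## Structural features

- The target is a depside, a diaryl ester with no stereocentre, in which ring A (numbered as the acetophenone) carries acetyl on C1, free hydroxyls on C2 and C4, the esterified oxygen on C3, hydrogen on C5 and pentyl on C6.
- Ring B (numbered as the benzoate) carries the carboxyl carbon on C1, methoxy on C2, hydroxyl on C4 and propyl on C6.
- The rings are joined only by the ester C(=O)–O bond, which runs from C1 of ring B to the central one of the three contiguous oxygens of ring A.
- Fragile points are the aryl ester flanked by two free phenols (acyl shift or solvolysis once a neighbouring phenoxide forms), the air-sensitive vicinal triol of ring A, the electron-rich di-ortho-substituted benzoic acid (decarboxylation in hot acid) and the aryl ketone, which limits reductive methods.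
- The first difficulty is ring B: propyl, carboxyl and methoxy sit on three neighbouring carbons and the two oxygens must differ (methoxy on C2, hydroxyl on C4), which resorcinol chemistry does not deliver directly.
- The second difficulty is to join a doubly ortho-substituted acid to one oxygen out of three on ring A, and to the most crowded one.
- The key step exploits the C6-propyl, C1-carboxyl, C2-methoxy adjacency of ring B, the pattern that a 3-methoxyaryne produces when a carbon nucleophile adds at the aryne carbon remote from methoxy and an electrophile is taken up at the carbon next to it, while the C4 oxygen is carried along as a silyl ether.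

## Logic of the disconnections

**22 to 21.** The O–CH2Ph bond on the C4 oxygen of ring A is cut last. A neutral hydrogenolysis as the final operation generates no phenoxide, so the ester stays on the central oxygen. The gain is one protecting group. The forward step must stop at the benzylic C–O bond and spare the aryl ketone and the aryl ester.

**21 to 20.** The O–Si bond on the C4 oxygen of ring B is cut. This silyl ether is what the key step needs, and it is removed while the only free phenol of ring A is the chelated one. The fluoride source must be buffered so that no acyl shift or ester cleavage starts.

**20 to 9 and 17 (through 18 and 19).** The ester C–O bond is cut. It is the only bond between the rings, and cutting it gives two single-ring halves of similar size. The forward step must acylate the C3 oxygen of 17 and not the chelated C2 hydroxyl, between two doubly ortho-substituted partners. The acid is therefore activated as 18 and the phenol as dianion 19, whose non-conjugated C3 phenoxide is the more reactive site. The C4 oxygen of 17 carries benzyl and not silyl, because a silyl group next to a phenoxide can shift onto it and misdirect the acylation.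

**17 to 15 and 16.** The same O–benzyl bond is cut in the sense of its formation. 15 is simpler, and its three hydroxyls differ enough in acidity and hindrance that the C4 hydroxyl should react alone under a weak base. The forward step must stop at monoalkylation.

**15 to 14.** Three O–CH3 bonds are cut. Methyl ethers let the ring-building steps run on a robust, non-oxidisable substrate. The Lewis acid must cleave all three ethers without harming the ketone.

**14 to 12 and 13.** The ring–acetyl bond is cut. The two free positions of 12 are equivalent, so a Friedel–Crafts acylation has no regiochemical choice. Acylation must occur next to the pentyl chain, and any ortho-demethylation is harmless because the next step removes all methyl groups.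

**12 to 10 and 11.** The aryl–pentyl bond is cut. 10 is a purchasable arene with the three oxygens in place and a halogen para to the central one, exactly where the chain belongs. The coupling of a primary alkyl group must outrun β-hydride elimination.

**9 to 3, 4 and 5 (through 6, 7 and 8).** The C6–propyl and C1–carboxyl bonds of ring B are cut together. Both flank the position between fluorine and methoxy in 3: the fluorine-bearing carbon becomes C6 and the lithiated carbon becomes C1. A 1,3,5-trisubstituted benzene thus becomes the fully substituted acid in one operation, with the two oxygens already different. The forward step needs lithiation at one of three ring positions, addition to 7 in one direction, and no competing nucleophile.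

**3 to 1 and 2.** The O–Si bond is cut. The silyl group is chosen bulky and non-coordinating so that it shields its own ortho positions from the base. The forward step is a routine silylation.

## Other disconnections considered

Alternative 1: Ring A would be opened at two ring bonds, C1–C6 (between the acetyl-bearing and pentyl-bearing carbons) and C3–C4.
- Forward step: in ethanol with NaOEt the enolate of pentane-2,4-dione A3 would add to ethyl (E)-oct-2-enoate A2. A methyl ketone enolate of the adduct would then close onto the ester in a Claisen condensation to give trans-4-acetyl-5-pentylcyclohexane-1,3-dione A1, a racemate whose two stereocentres vanish on aromatisation.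
- In favour: A2 and A3 are cheap acyclic inputs, no transition metal and no BBr3 are needed, and acetyl and pentyl are placed on neighbouring carbons by construction.
- Against: A1 has oxygen only on the carbons that become C2 and C4 of ring A. Dehydrogenation would lead to the resorcinol 1-(2,4-dihydroxy-6-pentylphenyl)ethan-1-one A4, and A4 lacks the C3 oxygen, so that oxygen would have to be installed on the methylene between the two carbonyls of A1 before aromatisation. Ethoxide can also remove the acetyl group by retro-Claisen cleavage, and conjugate addition to the β-alkyl enoate A2 is slow.
- Comparison on structure: the chosen route buys the 1,2,3-trioxygenated ring in 10 and needs no oxidation, whereas the alternative must add an oxygen and adjust the oxidation level.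
- Comparison on mechanism: both are well understood, and the alternative is the equal of steps 3 and 4 in fixing acetyl next to pentyl. It would be the better plan in one respect: an oxygen introduced separately at C3 is distinct from its neighbours from the start, whereas 15 has to be differentiated through acidity and chelation.
- Comparison on step economy: ring formation, oxygenation, aromatisation and protection would be at least as long as the four steps to 17, and ring B would still require the key step.

Alternative 2: Ring B would be cut at C1–C2 and C5–C6.
- Forward step: 1,1-dimethoxy-3-(trimethylsilyloxy)buta-1,3-diene A6 and methyl hex-2-ynoate A7 would combine on heating, the nucleophilic CH2 terminus of A6 bonding to the propyl-bearing carbon of A7. The adduct would aromatise by expelling one acetal methoxy group and shedding the silyl group to give methyl 4-hydroxy-2-methoxy-6-propylbenzoate A5.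
- In favour: the polarity of both partners fixes the orientation, the two oxygens emerge different, and no organolithium, cryogenic step or site-selective metalation is involved.
- Against: A7, an alkynoate with an alkyl group on its β-carbon, is a sluggish dienophile, and A6 is a sensitive ketene acetal that must be prepared first. A5 is the methyl ester of a doubly ortho-substituted, electron-rich benzoic acid, so silylation of the C4 hydroxyl and a difficult ester cleavage (slow saponification, possible decarboxylation or loss of the silyl ether) lie between A5 and 9.
- Comparison on structure: both plans deliver the whole ring B pattern with the oxygens differentiated, so the alternative is the equal of the chosen plan here.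
- Comparison on mechanism: its regiocontrol rests on one polarity argument and not on two separate selectivities, so it is the better plan on that point.
- Comparison on step economy: the chosen route reaches 9 in two steps with the acid free and the phenol protected. The alternative would need diene preparation, cycloaddition, silylation and ester cleavage.

Alternative 3: Ring B would be cut at C1–C6 only.
- Forward step: in dilute aqueous KOH the C2 carbanion of methyl 3,5,7-trioxodecanoate A9 would attack the C7 ketone. Loss of water and enolisation of the remaining carbonyls would then deliver methyl 2,4-dihydroxy-6-propylbenzoate A8.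
- In favour: a biomimetic closure in which one C–C bond forms the ring and sets carboxyl next to propyl, in aqueous base without metal reagents.
- Against: A9 is an unstable poly-β-carbonyl compound that must be assembled by polyanion acylation, and it can also close by Claisen acylation or lactonise to a pyranone. A8 has two free hydroxyls, and the one that must become methoxy is the chelated, less reactive C2 hydroxyl. The C4 hydroxyl of A8 would therefore have to be protected, the C2 hydroxyl methylated under forcing conditions, and the hindered methyl ester cleaved.
- Comparison on structure: the chosen plan has the C2 methoxy in place from 1 and never has to tell two ring B hydroxyls apart, whereas the alternative makes them alike.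
- Comparison on mechanism: the ring formation of the alternative is operationally simpler and, being free of organometallic reagents, is the better of the two for scale.
- Comparison on step economy: about six operations from simple esters to 9, against two.

Key step: step 2

Remark: 4 and 11 are assumed to be purchased ethereal solutions, and on ring A the oxygen next to the acylation site is assumed to be best masked as a benzyl ether with the chelated C2 hydroxyl left free, since a silyl group beside a phenoxide can migrate.

Step 1
Reactants: 1 3-fluoro-5-methoxyphenol; 2 chlorotri(propan-2-yl)silane
Product: 3 (3-fluoro-5-methoxyphenoxy)tri(propan-2-yl)silane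
Conditions: imidazole (2.2 equiv), DMF, rt
Reagents that add atoms: chlorotri(propan-2-yl)silane (2), CC(C)[Si](Cl)(C(C)C)C(C)C
Why: Silylation of a phenol through the N-silylimidazolium species; the triisopropylsilyl group is chosen because it withstands n-BuLi and Grignard reagents and shields its two ortho positions without coordinating lithium.

Step 2
Reactants: 3 (3-fluoro-5-methoxyphenoxy)tri(propan-2-yl)silane; 4 propylmagnesium chloride; 5 carbon dioxide
Product: 9 2-methoxy-6-propyl-4-{[tri(propan-2-yl)silyl]oxy}benzoic acid, via aryllithium 6 (not isolated), via aryne 7 (not isolated), via arylmagnesium chloride 8 (not isolated)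
Conditions: n-BuLi (0.98 equiv), THF, −78 °C, 1 h; cannulate into 4 (3 equiv), THF/Et2O, −78 °C → rt, 12 h; CO2 (dry gas), −40 °C → rt; 1 M HCl to pH 3
Reagents that add atoms: propylmagnesium chloride (4), CCC[Mg]Cl; carbon dioxide (5), O=C=O
Why: n-BuLi removes the ring hydrogen between fluorine and methoxy, the most acidic one because fluorine acidifies it inductively and methoxy binds lithium, whereas the two positions next to the silyl ether are shielded by a group that does not coordinate; this gives aryllithium 6, which is stable at −78 °C. Once 6 is in contact with the excess of 4 and the mixture warms, the ortho-metalated fluoroarene loses metal fluoride (written as LiF) and aryne 7 forms. The methoxy group on the carbon next to the triple bond withdraws electron density through the sigma framework and distorts 7 so that the aryne carbon remote from oxygen is the more electrophilic; the propyl group of 4 adds there and the carbon–magnesium bond of 8 forms next to methoxy, where the negative charge is stabilised inductively and by O–Mg coordination. CO2 then inserts into that hindered but reactive aryl–magnesium bond and acidification gives 9, so the C6–propyl and C1–carboxyl bonds of ring B are made in one flask. The closest known reaction type is the three-component aryne coupling in which a lithiated fluoroanisole, a Grignard reagent and an electrophile give a 1,2,3-trisubstituted arene (carbomagnesiation of a 3-alkoxyaryne followed by electrophilic trapping). No ring is closed and no stereocentre is formed. Two selectivities are needed: the site of lithiation, secured by the fluorine/methoxy pair and the bulk of the triisopropylsilyl group, and the direction of addition to 7, secured by the methoxy group. Using slightly less than one equivalent of n-BuLi and adding 6 to an excess of 4 should keep butyl–metal species and free 6 away from 7, which suppresses butyl incorporation and aryl–aryne self-coupling.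

Step 3
Reactants: 10 5-bromo-1,2,3-trimethoxybenzene; 11 pentylmagnesium bromide
Product: 12 1,2,3-trimethoxy-5-pentylbenzene
Conditions: PdCl2(dppf) (2 mol %), THF/Et2O, reflux
Reagents that add atoms: pentylmagnesium bromide (11), CCCCC[Mg]Br
Why: Kumada coupling (oxidative addition of the aryl bromide to zerovalent palladium, transmetalation, reductive elimination); the wide bite angle of dppf speeds reductive elimination of the primary alkyl group ahead of β-hydride elimination.

Step 4
Reactants: 12 1,2,3-trimethoxy-5-pentylbenzene; 13 acetyl chloride
Product: 14 1-(2,3,4-trimethoxy-6-pentylphenyl)ethan-1-one
Conditions: AlCl3 (1.3 equiv), CH2Cl2, 0 °C; then ice/1 M HCl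
Reagents that add atoms: acetyl chloride (13), CC(Cl)=O
Why: Friedel–Crafts acylation; the two free ring positions of 12 are equivalent and each is para to one methoxy and ortho to another, so only one ketone can form and it is deactivated toward a second acylation. Any material that loses the methyl group ortho to the ketone under AlCl3 converges with 14 in step 5.

Step 5
Reactants: 14 1-(2,3,4-trimethoxy-6-pentylphenyl)ethan-1-one
Product: 15 1-(2,3,4-trihydroxy-6-pentylphenyl)ethan-1-one
Conditions: BBr3 (5 equiv), CH2Cl2, −78 °C → rt; then H2O, 0 °C; work-up under argon
Reagents that add atoms: none
Why: Lewis-acid cleavage of aryl methyl ethers (boron coordinates the ether oxygen and bromide attacks the methyl group by SN2); the ketone and the alkyl chain are inert and the excess allows for BBr3 bound to the carbonyl.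

Step 6
Reactants: 15 1-(2,3,4-trihydroxy-6-pentylphenyl)ethan-1-one; 16 benzyl bromide
Product: 17 1-[4-(benzyloxy)-2,3-dihydroxy-6-pentylphenyl]ethan-1-one
Conditions: 16 (1.05 equiv), NaHCO3 (1.5 equiv), DMF, 40 °C, argon
Reagents that add atoms: benzyl bromide (16), BrCc1ccccc1
Why: Williamson etherification of the most acidic phenol; the C4 hydroxyl is para to the acetyl group and flanked by only one substituent, so a weak base should ionise it alone, while the C2 hydroxyl is chelated to the ketone and the C3 hydroxyl is flanked on both sides.

Step 7
Reactants: 9 2-methoxy-6-propyl-4-{[tri(propan-2-yl)silyl]oxy}benzoic acid; 17 1-[4-(benzyloxy)-2,3-dihydroxy-6-pentylphenyl]ethan-1-one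
Product: 20 3-acetyl-6-(benzyloxy)-2-hydroxy-4-pentylphenyl 2-methoxy-6-propyl-4-{[tri(propan-2-yl)silyl]oxy}benzoate, via acid chloride 18 (not isolated), via disodium diolate 19 (not isolated)
Conditions: 9 (1.1 equiv), Me2C=C(Cl)NMe2 (1.05 equiv), CH2Cl2, 0 °C → rt (gives 18); separately 17, NaH (2.1 equiv), THF, 0 °C, argon (gives 19); add 18 to 19, 0 °C → rt; cold 0.5 M HCl
Reagents that add atoms: none
Why: Acid chloride formation with an α-chloroenamine under neutral conditions (no HCl, so the aryl silyl ether is safe), then nucleophilic acyl substitution by a phenoxide. In dianion 19 the C2 oxygen is conjugated with the acetyl group and held in a sodium chelate, so the more basic C3 phenoxide should react first, as in the dianion method for 3-O-functionalisation of 2,3-dihydroxyaryl carbonyl compounds. The C3 ester is also the thermodynamic isomer because it keeps the hydroxyl–carbonyl chelate.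

Step 8
Reactants: 20 3-acetyl-6-(benzyloxy)-2-hydroxy-4-pentylphenyl 2-methoxy-6-propyl-4-{[tri(propan-2-yl)silyl]oxy}benzoate
Product: 21 3-acetyl-6-(benzyloxy)-2-hydroxy-4-pentylphenyl 4-hydroxy-2-methoxy-6-propylbenzoate
Conditions: Bu4NF (1.1 equiv), AcOH (1.5 equiv), THF, 0 °C
Reagents that add atoms: none
Why: Fluoride-induced cleavage of an aryl silyl ether, driven by the Si–F bond; acetic acid keeps the phenols protonated, so neither acyl shift nor ester cleavage should start, and the benzyl ether and ketone are untouched.

Step 9
Reactants: 21 3-acetyl-6-(benzyloxy)-2-hydroxy-4-pentylphenyl 4-hydroxy-2-methoxy-6-propylbenzoate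
Product: 22 3-acetyl-2,6-dihydroxy-4-pentylphenyl 4-hydroxy-2-methoxy-6-propylbenzoate
Conditions: H2 (1 atm), Pd/C (10 wt %), EtOAc, rt
Reagents that add atoms: none
Why: Palladium-catalysed hydrogenolysis of the benzylic C–O bond; in neutral ethyl acetate at one atmosphere the hindered, chelated aryl ketone and the aryl ester should not be reduced, and the product forms without any base that could move the ester.

## Compound list

1 | 3-fluoro-5-methoxyphenol | COc1cc(O)cc(F)c1 | starting material
2 | chlorotri(propan-2-yl)silane | CC(C)[Si](Cl)(C(C)C)C(C)C | starting material
3 | (3-fluoro-5-methoxyphenoxy)tri(propan-2-yl)silane | COc1cc(F)cc(O[Si](C(C)C)(C(C)C)C(C)C)c1 | intermediate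
4 | propylmagnesium chloride | CCC[Mg]Cl | starting material
5 | carbon dioxide | O=C=O | starting material
6 | [2-fluoro-6-methoxy-4-{[tri(propan-2-yl)silyl]oxy}phenyl]lithium | COc1cc(O[Si](C(C)C)(C(C)C)C(C)C)cc(F)c1[Li] | intermediate
7 | 3-methoxy-5-{[tri(propan-2-yl)silyl]oxy}benzyne (1,2-didehydrobenzene, triple bond between the former C–F and C–Li carbons) | COC1=CC(O[Si](C(C)C)(C(C)C)C(C)C)=CC#C1 | intermediate
8 | [2-methoxy-6-propyl-4-{[tri(propan-2-yl)silyl]oxy}phenyl]magnesium chloride | CCCc1cc(O[Si](C(C)C)(C(C)C)C(C)C)cc(OC)c1[Mg]Cl | intermediate
9 | 2-methoxy-6-propyl-4-{[tri(propan-2-yl)silyl]oxy}benzoic acid | CCCc1cc(O[Si](C(C)C)(C(C)C)C(C)C)cc(OC)c1C(O)=O | intermediate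
10 | 5-bromo-1,2,3-trimethoxybenzene | COc1cc(Br)cc(OC)c1OC | starting material
11 | pentylmagnesium bromide | CCCCC[Mg]Br | starting material
12 | 1,2,3-trimethoxy-5-pentylbenzene | CCCCCc1cc(OC)c(OC)c(OC)c1 | intermediate
13 | acetyl chloride | CC(Cl)=O | starting material
14 | 1-(2,3,4-trimethoxy-6-pentylphenyl)ethan-1-one | CCCCCc1cc(OC)c(OC)c(OC)c1C(C)=O | intermediate
15 | 1-(2,3,4-trihydroxy-6-pentylphenyl)ethan-1-one | CCCCCc1cc(O)c(O)c(O)c1C(C)=O | intermediate
16 | benzyl bromide | BrCc1ccccc1 | starting material
17 | 1-[4-(benzyloxy)-2,3-dihydroxy-6-pentylphenyl]ethan-1-one | CCCCCc1cc(OCc2ccccc2)c(O)c(O)c1C(C)=O | intermediate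
18 | 2-methoxy-6-propyl-4-{[tri(propan-2-yl)silyl]oxy}benzoyl chloride | CCCc1cc(O[Si](C(C)C)(C(C)C)C(C)C)cc(OC)c1C(Cl)=O | intermediate
19 | disodium 3-acetyl-6-(benzyloxy)-4-pentylbenzene-1,2-bis(olate) | CCCCCc1cc(OCc2ccccc2)c([O-])c([O-])c1C(C)=O.[Na+].[Na+] | intermediate
20 | 3-acetyl-6-(benzyloxy)-2-hydroxy-4-pentylphenyl 2-methoxy-6-propyl-4-{[tri(propan-2-yl)silyl]oxy}benzoate | CCCCCc1cc(OCc2ccccc2)c(OC(=O)c2c(CCC)cc(O[Si](C(C)C)(C(C)C)C(C)C)cc2OC)c(O)c1C(C)=O | intermediate
21 | 3-acetyl-6-(benzyloxy)-2-hydroxy-4-pentylphenyl 4-hydroxy-2-methoxy-6-propylbenzoate | CCCCCc1cc(OCc2ccccc2)c(OC(=O)c2c(CCC)cc(O)cc2OC)c(O)c1C(C)=O | intermediate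
22 | 3-acetyl-2,6-dihydroxy-4-pentylphenyl 4-hydroxy-2-methoxy-6-propylbenzoate | CCCCCc1cc(O)c(OC(=O)c2c(CCC)cc(O)cc2OC)c(O)c1C(C)=O | target

## Step count and least certain steps

Total: 9 steps. Longest linear sequence: 7 steps (steps 3, 4, 5, 6, 7, 8 and 9). The ring B branch (steps 1 and 2) joins at step 7.

**Step 2 (key step).**
- What may go wrong: metalation at a ring position other than the one between fluorine and methoxy, or consumption of the aryne by the aryllithium itself (aryl–aryne self-coupling) or by residual butyl–metal species. Elimination may also be slow after transmetalation to magnesium.
- Fallback, setting out from 3: 3 would be lithiated as before but trapped with CO2 at −78 °C before any fluoride is lost, to give 2-fluoro-6-methoxy-4-{[tri(propan-2-yl)silyl]oxy}benzoic acid F1. F1 can be purified and its substitution pattern confirmed. Treatment of F1 with an excess of 4 in THF should then displace the ortho-fluoride by carboxylate-directed addition–elimination (SNAr of an unprotected ortho-fluorobenzoic acid with a Grignard reagent) at a temperature low enough to spare the methoxy group. The route is rejoined at 9. This makes the two bonds in separate operations and avoids a free aryne.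

**Step 7.**
- What may go wrong: slow acyl transfer between two doubly ortho-substituted partners, which would let acylation at the chelated C2 oxygen, oxygen-to-oxygen acyl shift or air oxidation of the dianion compete.
- Fallback, setting out from 9 and 17: the phenoxide/acid chloride pairing would be abandoned for an acid-mediated esterification. 9 and 17 would be condensed with trifluoroacetic anhydride in toluene or CH2Cl2 at rt, the mixed-anhydride (acylium) method used for hindered depsides, in which the neutral non-chelated phenol reacts and the chelated hydroxyl stays out. The route is rejoined at 20 and no new compound is made.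

**Step 6.**
- What may go wrong: loss of site selectivity (alkylation running on to the C3 oxygen) and oxidative degradation of the triol while it is partly ionised.
- Fallback, setting out from 15: a Mitsunobu etherification with benzyl alcohol, PPh3 and diisopropyl azodicarboxylate in THF at 0 °C. It runs without added base and engages the most acidic phenol, which is again the C4 hydroxyl. The route is rejoined at 17 and no new compound is made.

**Step 9.**
- What may go wrong: over-reduction of the aryl ketone at its benzylic carbon, or stalling of the hydrogenolysis through catalyst poisoning.
- Fallback, setting out from 15, with an allyl group replacing benzyl so that no hydrogen is needed: 15 would be alkylated with allyl bromide and NaHCO3 in DMF to 1-[2,3-dihydroxy-6-pentyl-4-(prop-2-en-1-yloxy)phenyl]ethan-1-one F2. Coupling with 9 as in step 7 would give 3-acetyl-2-hydroxy-4-pentyl-6-(prop-2-en-1-yloxy)phenyl 2-methoxy-6-propyl-4-{[tri(propan-2-yl)silyl]oxy}benzoate F3. Buffered Bu4NF/AcOH would give 3-acetyl-2-hydroxy-4-pentyl-6-(prop-2-en-1-yloxy)phenyl 4-hydroxy-2-methoxy-6-propylbenzoate F4. Finally Pd(PPh3)4 (a zerovalent palladium catalyst) with morpholine in THF at rt would transfer the allyl group to the amine. The route is rejoined at 22.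

## Further compounds

F1 | step 2 | 2-fluoro-6-methoxy-4-{[tri(propan-2-yl)silyl]oxy}benzoic acid | COc1cc(O[Si](C(C)C)(C(C)C)C(C)C)cc(F)c1C(O)=O
F0 | step 7 | none | none
F0 | step 6 | none | none
F2 | step 9 | 1-[2,3-dihydroxy-6-pentyl-4-(prop-2-en-1-yloxy)phenyl]ethan-1-one | CCCCCc1cc(OCC=C)c(O)c(O)c1C(C)=O
F3 | step 9 | 3-acetyl-2-hydroxy-4-pentyl-6-(prop-2-en-1-yloxy)phenyl 2-methoxy-6-propyl-4-{[tri(propan-2-yl)silyl]oxy}benzoate | CCCCCc1cc(OCC=C)c(OC(=O)c2c(CCC)cc(O[Si](C(C)C)(C(C)C)C(C)C)cc2OC)c(O)c1C(C)=O
F4 | step 9 | 3-acetyl-2-hydroxy-4-pentyl-6-(prop-2-en-1-yloxy)phenyl 4-hydroxy-2-methoxy-6-propylbenzoate | CCCCCc1cc(OCC=C)c(OC(=O)c2c(CCC)cc(O)cc2OC)c(O)c1C(C)=O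
A1 | alternative 1 | trans-4-acetyl-5-pentylcyclohexane-1,3-dione (racemic, one enantiomer drawn) | CCCCC[C@H]1CC(=O)CC(=O)[C@@H]1C(C)=O
A2 | alternative 1 | ethyl (E)-oct-2-enoate | CCCCC/C=C/C(=O)OCC
A3 | alternative 1 | pentane-2,4-dione | CC(=O)CC(C)=O
A4 | alternative 1 | 1-(2,4-dihydroxy-6-pentylphenyl)ethan-1-one | CCCCCc1cc(O)cc(O)c1C(C)=O
A5 | alternative 2 | methyl 4-hydroxy-2-methoxy-6-propylbenzoate | CCCc1cc(O)cc(OC)c1C(=O)OC
A6 | alternative 2 | 1,1-dimethoxy-3-(trimethylsilyloxy)buta-1,3-diene | COC(OC)=CC(=C)O[Si](C)(C)C
A7 | alternative 2 | methyl hex-2-ynoate | CCCC#CC(=O)OC
A8 | alternative 3 | methyl 2,4-dihydroxy-6-propylbenzoate | CCCc1cc(O)cc(O)c1C(=O)OC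
A9 | alternative 3 | methyl 3,5,7-trioxodecanoate | CCCC(=O)CC(=O)CC(=O)CC(=O)OC
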